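**Easy count.** The easy step is a reagent balance, as on any tank: a mono adduct carries one reagent and a double product carries two. So the reagent charged, less the mono adduct, should buy double product at two to one.

| flask | starting material | reagent | remark | time |
|---|---|---|---|---|
| Friday's | 1 M | 1.1 M | run made earlier |  |
| Saturday's | 1 M | 1.6 M | run made earlier |  |
| Monday's | 1 M | 2 M | run made earlier |  |
| alpha | 1.0 M | 1.00 M |  | 8.0 d |
| theta | 1.0 M | 1.50 M |  | 8.0 d |
| epsilon | 1.0 M | 2.50 M |  | 8.0 d |

- Friday's (time / d: double product / %, mono adduct / %): 1.04: 21, 28; 2.50: 34, 26; 3.00: 34, 29; 5.00: 34, 31; 6.00: 35, 26
- Saturday's (time / d: double product / %, mono adduct / %): 1.04: 36, 26; 2.50: 53, 21; 3.00: 56, 22; 5.00: 60, 20; 6.00: 62, 18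
- Monday's (time / d: double product / %, mono adduct / %): 1.04: 47, 23; 2.50: 61, 17; 3.00: 65, 13; 5.00: 80, 12; 6.00: 79, 6

(each reading ± 2 percentage points)

- the analysis behind the earlier runs scatters by 2 percentage points, standard deviation

* amount of double product at the end, in percent of the starting material charged, for each flask in turn (alpha, theta, epsilon)

**Reagent price.** I test this on the mean of the last two readings of each run. Mono adduct then reads 28.5% on Friday and 19.0% on Saturday. Reagent charged minus mono adduct, divided by double product, comes to 2.36 on Friday, 2.31 on Saturday and 2.40 on Monday. With 2 percentage points of scatter on a reading, I carry their mean, 2.36, as the reagent price: reagent paid per double product, treating reagent as the limiting reagent. It is higher than the plain count of two.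

**Low end.** A straight line through the mono adduct readings gives 30.4% for flask alpha and 20.9% for flask theta. At the reagent price, I estimate 29.5% double product for flask alpha and 54.7% for flask theta.

**The border.** With mono adduct taken as nil, the rule stops at a charge ratio equal to the price. Flask epsilon has a ratio of 2.50, above the price, so its reagent would buy 106%. One starting material gives one double product, so I cap my estimate for flask epsilon at 100%.

**The result.** The forecast gives 30%, 55% and 92%, on the ground of “a slow parallel reagent loss”. The flasks give 33.0%, 61.0% and 80.9%, against my 29.5%, 54.7% and the cap of 100%.

    reagent + mono adduct → over-reaction product (k = 0.00180 /M/h)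
    reagent + mono adduct → double product + by-product (k = 0.0940 /M/h)
    mono adduct ⇌ isomer of the product (K = 0.110, k = 0.160 /h)
    starting material + reagent → mono adduct + by-product (k = 0.0670 /M/h)
    reagent + double product ⇌ triple product + by-product (K = 1.30, k = 0.0250 /M/h)

**Flask epsilon.** At 4.00 d, flask epsilon holds 1.21% starting material and 75.7% double product, and the step from double to triple product has run beside the two additions, with 18.2% triple product standing. At 8.00 d, flask epsilon holds 16.7% triple product and 13.6% of its own reagent charge, so with the reagent still there taken off the charge, the reagent price comes to 2.67 in flask epsilon and, reckoned the same way, 2.12 in flask theta.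

The data come from a simulation on assumed constants; the scatter is artificial.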